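**Plan**

1. Atom numbers used below: ring C1–C10 with C1=C10 (C10 carries the CHO carbon C14), C2 (OH), C4=C5 (C4 carries C15H2OAc), C6 (lactone O), C7, C8 (isovalerate); lactone C12(=O)–C11(=C13H2).
2. Retrosynthetic cuts, in this order: C1–C2 (ten-membered ring, alkenyl iodide plus aldehyde), C7–C11 (lactone ring), C3–C4 (Negishi), C5–C6 (alkynylation), C7=C8 (cross-metathesis), C9–C10 (carbomagnesiation).
3. Forward: the open chain is grown linearly from the C1/C10/C14 end out of small building blocks, the γ-lactone is closed on the open chain (step 9), and the ten-membered carbocycle is closed last (step 15).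
4. Enabling feature: the lactone atoms O–C6–C7–C11(=C13)–C12 lie next to the oxygen-bearing C8, so an acrylate on O6 plus a trans-7,8-epoxide already hold every atom of the α-methylene lactone and the C8–O bond. A phosphine-triggered Morita–Baylis–Hillman-type epoxide opening then makes the C7–C11 bond, the ring, the C7 and C8 stereocentres and the exocyclic methylene in one operation.
5. Stereochemistry: C6 by catalyst-controlled alkynylation; C7/C8 by matched Sharpless epoxidation, relayed with inversion at C7; C2 by CBS reduction of the macrocyclic enone; C1=C10 geometry by anti-carbomagnesiation, C4=C5 geometry by trans-hydroalumination.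

Key step: step 9

Assumption: the (R,R) antipode of ProPhenol is taken to be the one that gives the 6S carbinol 9; the matched epoxidation of step 7 removes the minor enantiomer in any case, and the (S,S) ligand is the direct remedy if the sense proves opposite.

Step 1
Reactants: 1 3-(trimethylsilyl)prop-2-yn-1-ol; 2 allylmagnesium bromide
Product: 4 (2E)-2-(prop-2-en-1-yl)-3-(trimethylsilyl)prop-2-en-1-ol (SiMe3 cis to the allyl group), via alkenylmagnesium alkoxide chelate 3 (not isolated)
Conditions: allylMgBr (3 equiv), Et2O, 0 °C → reflux; aq NH4Cl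
Reagents that add atoms: none
Why: Alkoxide-directed anti-carbomagnesiation of a propargylic alcohol puts the allyl group on the alkyne carbon next to CH2O and magnesium on the silyl-bearing carbon inside a five-membered chelate, so that protonation should leave SiMe3 cis to the allyl group (C9) and trans to CH2OH (C14), the C1=C10 geometry needed later.

Step 2
Reactants: 4 (2E)-2-(prop-2-en-1-yl)-3-(trimethylsilyl)prop-2-en-1-ol
Product: 5 tert-butyldimethylsilyl ether of 4
Conditions: TBSCl, imidazole, DMF, 0 → 23 °C
Reagents that add atoms: tert-butyldimethylsilyl chloride, CC(C)(C)[Si](C)(C)Cl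
Why: Standard silylation of a primary alcohol, which masks O14 until the last two steps.

Step 3
Reactants: 5 tert-butyldimethylsilyl ether of 4; 6 (E)-but-2-enal
Product: 7 (2E,5E)-5-[(tert-butyldimethylsilyloxy)methyl]-6-(trimethylsilyl)hexa-2,5-dienal
Conditions: second-generation Grubbs catalyst (5 mol %), (E)-but-2-enal (5 equiv), CH2Cl2, 40 °C
Reagents that add atoms: none
Why: Olefin cross-metathesis of the terminal alkene with crotonaldehyde should give the E-enal (C6–C8), while the trisubstituted alkenylsilane is too hindered to take part.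

Step 4
Reactants: 7 (2E,5E)-5-[(tert-butyldimethylsilyloxy)methyl]-6-(trimethylsilyl)hexa-2,5-dienal; 8 1-methoxy-4-[(prop-2-yn-1-yloxy)methyl]benzene
Product: 9 (4S,5E,8E)-8-[(tert-butyldimethylsilyloxy)methyl]-1-[(4-methoxybenzyl)oxy]-9-(trimethylsilyl)nona-5,8-dien-2-yn-4-ol
Conditions: Me2Zn (3 equiv), (R,R)-ProPhenol (20 mol %), Ph3P=O (40 mol %), toluene, 4 °C
Reagents that add atoms: none
Why: Zinc–ProPhenol-catalysed enantioselective alkynylation of an enal is a 1,2-addition in which the dinuclear zinc catalyst delivers the alkynyl group to one face of the aldehyde, which sets C6 (S in 9; the same spatial arrangement is named 6R from 14 onward).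

Step 5
Reactants: 9 (4S,5E,8E)-8-[(tert-butyldimethylsilyloxy)methyl]-1-[(4-methoxybenzyl)oxy]-9-(trimethylsilyl)nona-5,8-dien-2-yn-4-ol
Product: 11 (2Z,4S,5E,8E)-8-[(tert-butyldimethylsilyloxy)methyl]-2-iodo-1-[(4-methoxybenzyl)oxy]-9-(trimethylsilyl)nona-2,5,8-trien-4-ol, via cyclic alkenylalanate 10 (not isolated)
Conditions: NaAlH2(OCH2CH2OMe)2 (2.2 equiv), THF, −20 → 0 °C; EtOAc; I2, THF, −78 °C
Reagents that add atoms: iodine, [I][I]
Why: Hydroxyl-directed trans-hydroalumination of the propargylic alcohol places hydride on C5 and aluminium on C4, and iodinolysis with retention should give the alkenyl iodide with iodine cis to C6, the low temperature keeping the alanate from expelling the neighbouring ether oxygen as an allene.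

Step 6
Reactants: 11 (2Z,4S,5E,8E)-2-iodo trienol; 12 (1,3-dioxolan-2-ylmethyl)zinc bromide
Product: 13 (2E,4S,5E,8E)-8-[(tert-butyldimethylsilyloxy)methyl]-2-(1,3-dioxolan-2-ylmethyl)-1-[(4-methoxybenzyl)oxy]-9-(trimethylsilyl)nona-2,5,8-trien-4-ol
Conditions: PdCl2(dppf) (5 mol %), 12 (3.5 equiv), THF, 50 °C
Reagents that add atoms: none
Why: Negishi coupling of an alkenyl iodide with an alkylzinc halide proceeds with retention of alkene geometry, so the C3–C2 unit (C2 already at the aldehyde level as a dioxolane) should end cis to C6 and CH2OPMB trans, which is the C4=C5 geometry of the target.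

Step 7
Reactants: 13 (2E,4S,5E,8E)-dioxolanylmethyl trienol
Product: 14 (6R,7R,8R)-epoxy alcohol: 13 in which the C7=C8 bond has become a trans-oxirane whose oxygen is anti (erythro) to the C6 hydroxyl
Conditions: Ti(OiPr)4 (1.0 equiv), D-(−)-diisopropyl tartrate (1.2 equiv), tBuOOH (2 equiv), 4 Å molecular sieves, CH2Cl2, −20 °C
Reagents that add atoms: tert-butyl hydroperoxide, CC(C)(C)OO
Why: Sharpless epoxidation of a secondary allylic alcohol in the matched sense: with the D-(−)-tartrate the carbinol configuration of 13 is the fast-reacting one for the E-disubstituted C7=C8 bond and should give the erythro epoxy alcohol, whereas the trisubstituted C4=C5 bond is mismatched and carries a cis substituent, and any minor C6 enantiomer is left behind by kinetic resolution.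

Step 8
Reactants: 14 (6R,7R,8R)-epoxy alcohol; 15 acryloyl chloride
Product: 16 6-O-acrylate of 14 (6R,7S,8R by the changed CIP ranking; no centre altered)
Conditions: acryloyl chloride (1.5 equiv), iPr2NEt, CH2Cl2, −78 → 0 °C
Reagents that add atoms: none
Why: O-acylation of a secondary alcohol with an acid chloride and a hindered amine at low temperature should leave the epoxide and both acetal-type groups untouched.

Step 9
Reactants: 16 6-O-acrylate of 14
Product: 19 (6R,7R,8R)-lactone alcohol: 3-methylidene-γ-butyrolactone carrying on C6 the arm (E)-CH=C(CH2OPMB)CH2(1,3-dioxolan-2-yl) and on C7, trans to it, the arm CH(OH)CH2C(CH2OTBS)=CH–SiMe3, via phosphonium enolate 17 (not isolated), via phosphonium alkoxide lactone 18 (not isolated)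
Conditions: PMe3 (0.5 equiv), tBuOH/THF (4:1), 0.01 M, 23 °C
Reagents that add atoms: none
Why: Proposed new method: PMe3 adds reversibly to the acrylate β-carbon C13 to give phosphonium enolate 17, whose α-carbon C11 attacks the epoxide carbon C7 anti to the C7–O bond (the epoxide being activated by hydrogen bonding to tBuOH), and lactone 18 then loses PMe3 by proton transfer from C11 and E1cB elimination, which unveils the C11=C13 methylene and turns the phosphine over. The closest known reaction types are the phosphine-mediated intramolecular Morita–Baylis–Hillman alkylation of enones by tethered epoxides and the intramolecular Rauhut–Currier reaction, and the extension made here is from an enone to the acrylate ester of a 2,3-epoxy alcohol. The γ-lactone ring (O–C6–C7–C11–C12) closes in the 5-exo-tet mode, the breaking C7–O bond lying outside the new ring. C7 is set by SN2 inversion and C8 keeps the epoxide oxygen with retention, so both centres are relayed from the Sharpless epoxide, C6 is untouched and the lactone is trans-substituted (H6 and H7 anti). The step needs attack at C7 and not 6-endo attack at C8, which the three-atom tether and the unactivated C8 should secure, and it needs the C8 alkoxide to be protonated before it can re-open the lactone toward the 8,12-olide, which the protic medium is there to ensure, high dilution guarding against intermolecular Rauhut–Currier dimerisation.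

Step 10
Reactants: 19 (6R,7R,8R)-lactone alcohol; 20 3-methylbutanoyl chloride
Product: 21 8-O-(3-methylbutanoate) of 19
Conditions: isovaleryl chloride, pyridine, DMAP (cat.), CH2Cl2, 0 °C
Reagents that add atoms: none
Why: Acylation of the secondary C8 alcohol installs the isovalerate of the target and at the same time removes the hydroxyl that could migrate the lactone.

Step 11
Reactants: 21 8-O-(3-methylbutanoate) of 19
Product: 22 C15 alcohol: 21 with the 4-methoxybenzyl ether cleaved to CH2OH
Conditions: DDQ, CH2Cl2/pH 7 buffer (10:1), 0 °C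
Reagents that add atoms: none
Why: Oxidative cleavage of a 4-methoxybenzyl ether with DDQ under buffered two-phase conditions should spare the silyl ether, the dioxolane, the alkenylsilane and the esters, and no free allylic carbinol is present to be oxidised.

Step 12
Reactants: 22 C15 alcohol; 23 acetic anhydride
Product: 24 C15 acetate: 22 with CH2OAc on C4
Conditions: Ac2O, pyridine, DMAP (cat.), CH2Cl2, 0 °C
Reagents that add atoms: none
Why: Acetylation of the only free (primary allylic) hydroxyl gives the C15 acetate of the target.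

Step 13
Reactants: 24 C15 acetate
Product: 25 C1 iodide: 24 with iodine in place of SiMe3 (iodine cis to C9)
Conditions: NIS, 2,6-lutidine, (CF3)2CHOH/CH2Cl2, 0 °C
Reagents that add atoms: N-iodosuccinimide, O=C1CCC(=O)N1I
Why: Ipso-iododesilylation of the alkenylsilane through a β-silyl-stabilised cation proceeds with retention of geometry in hexafluoroisopropanol, and the other alkenes, which are electron-poor or lack silicon, should not react.

Step 14
Reactants: 25 C1 iodide
Product: 27 C2 aldehyde: 25 with the dioxolane converted into CH2CHO on C4, via N-alkylcollidinium triflate 26 (not isolated)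
Conditions: Et3SiOTf, 2,4,6-collidine, CH2Cl2, 0 °C; H2O
Reagents that add atoms: water, O
Why: Silyl triflate and collidine open the dioxolane to a pyridinium-type N,O-acetal that water hydrolyses to the aldehyde under nearly neutral conditions, which should avoid the aqueous acid that would move the β,γ-double bond into conjugation or cleave the silyl ether.

Step 15
Reactants: 27 C2 aldehyde
Product: 28 ten-membered carbinol with C14–OTBS, as a mixture of C2 epimers (6R,7R,8R)
Conditions: CrCl2 (10 equiv), NiCl2 (0.1 equiv), DMSO/THF (3:1), 0.002 M, 23 °C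
Reagents that add atoms: none
Why: Nozaki–Hiyama–Kishi reaction, in which the alkenyl iodide is activated by zerovalent nickel formed in situ and passed to trivalent chromium, adds chemoselectively to the aldehyde with retention of the C1=C10 geometry under high dilution, and both C2 epimers are carried on because C2 is reset in steps 16 and 17.

Step 16
Reactants: 28 ten-membered carbinol (C2 epimers)
Product: 29 ten-membered C2 ketone (enone conjugated with C1=C10)
Conditions: Dess–Martin periodinane, NaHCO3, CH2Cl2, 0 °C
Reagents that add atoms: none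
Why: Buffered Dess–Martin oxidation of the secondary allylic alcohol converges both epimers on one enone without base that could move the C4=C5 bond into conjugation.

Step 17
Reactants: 29 ten-membered C2 ketone
Product: 30 (2S,6R,7R,8R)-ten-membered allylic alcohol with C14–OTBS
Conditions: (R)-2-methyl-CBS-oxazaborolidine (0.5 equiv), catecholborane, toluene, −78 °C
Reagents that add atoms: none
Why: Corey–Bakshi–Shibata reduction in which the alkenyl group (C1) acts as the large and the C3 methylene as the small substituent, so that the (R)-catalyst should deliver hydride to the face giving the 2S alcohol, while catecholborane at low temperature leaves the esters, the lactone and its exocyclic alkene alone.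

Step 18
Reactants: 30 (2S)-allylic alcohol with C14–OTBS
Product: 31 (2S,6R,7R,8R)-2,14-diol
Conditions: HF·pyridine, pyridine, THF, 0 → 23 °C
Reagents that add atoms: none
Why: Buffered fluoride cleavage of the primary silyl ether is compatible with the acetate, the isovalerate and the α-methylene lactone.

Step 19
Reactants: 31 (2S,6R,7R,8R)-2,14-diol
Product: 32 target CNP0524123.1
Conditions: TEMPO (20 mol %), PhI(OAc)2, CH2Cl2, 23 °C
Reagents that add atoms: none
Why: The oxoammonium oxidation (TEMPO with PhI(OAc)2) is selective for the primary allylic alcohol over the secondary one, and since C2 stands trans to C14 across C1=C10 the remaining hydroxyl cannot close a lactol onto the new aldehyde.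

**Compound list**

1 | 3-(trimethylsilyl)prop-2-yn-1-ol | C[Si](C)(C)C#CCO | starting material
2 | allylmagnesium bromide | C=CC[Mg]Br | starting material
3 | (E)-[2-(bromomagnesiooxymethyl)-1-(trimethylsilyl)penta-1,4-dien-1-yl]magnesium bromide (Mg on carbon cis to CH2O) | C=CC/C(CO[Mg]Br)=C(/[Mg]Br)[Si](C)(C)C | intermediate
4 | (2E)-2-(prop-2-en-1-yl)-3-(trimethylsilyl)prop-2-en-1-ol | C[Si](C)(C)/C=C(/CO)CC=C | intermediate
5 | tert-butyldimethylsilyl ether of 4 | C[Si](C)(C)/C=C(/CO[Si](C)(C)C(C)(C)C)CC=C | intermediate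
6 | (E)-but-2-enal | C/C=C/C=O | starting material
7 | (2E,5E)-5-[(tert-butyldimethylsilyloxy)methyl]-6-(trimethylsilyl)hexa-2,5-dienal | O=C/C=C/C/C(CO[Si](C)(C)C(C)(C)C)=C\[Si](C)(C)C | intermediate
8 | 1-methoxy-4-[(prop-2-yn-1-yloxy)methyl]benzene | C#CCOCc1ccc(OC)cc1 | starting material
9 | (4S,5E,8E)-8-[(tert-butyldimethylsilyloxy)methyl]-1-[(4-methoxybenzyl)oxy]-9-(trimethylsilyl)nona-5,8-dien-2-yn-4-ol | COc1ccc(COCC#C[C@@H](O)/C=C/C/C(CO[Si](C)(C)C(C)(C)C)=C\[Si](C)(C)C)cc1 | intermediate
10 | sodium alanate with the five-membered ring Al–O6–C6–C5=C4 and two 2-methoxyethoxy groups on aluminium | [Na+].COCCO[Al-]1(OCCOC)O[C@@H](/C=C/C/C(CO[Si](C)(C)C(C)(C)C)=C\[Si](C)(C)C)C=C1COCc1ccc(OC)cc1 | intermediate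
11 | (2Z,4S,5E,8E)-8-[(tert-butyldimethylsilyloxy)methyl]-2-iodo-1-[(4-methoxybenzyl)oxy]-9-(trimethylsilyl)nona-2,5,8-trien-4-ol | COc1ccc(COC/C(I)=C/[C@@H](O)/C=C/C/C(CO[Si](C)(C)C(C)(C)C)=C\[Si](C)(C)C)cc1 | intermediate
12 | (1,3-dioxolan-2-ylmethyl)zinc bromide | Br[Zn]CC1OCCO1 | starting material
13 | (2E,4S,5E,8E)-8-[(tert-butyldimethylsilyloxy)methyl]-2-(1,3-dioxolan-2-ylmethyl)-1-[(4-methoxybenzyl)oxy]-9-(trimethylsilyl)nona-2,5,8-trien-4-ol | COc1ccc(COC/C(CC2OCCO2)=C/[C@@H](O)/C=C/C/C(CO[Si](C)(C)C(C)(C)C)=C\[Si](C)(C)C)cc1 | intermediate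
14 | (6R,7R,8R)-epoxy alcohol (trans-7,8-oxirane, oxygen anti to the C6 hydroxyl) | COc1ccc(COC/C(CC2OCCO2)=C/[C@@H](O)[C@H]2O[C@@H]2C/C(CO[Si](C)(C)C(C)(C)C)=C\[Si](C)(C)C)cc1 | intermediate
15 | acryloyl chloride | C=CC(=O)Cl | starting material
16 | 6-O-acrylate of 14 | COc1ccc(COC/C(CC2OCCO2)=C/[C@@H](OC(=O)C=C)[C@H]2O[C@@H]2C/C(CO[Si](C)(C)C(C)(C)C)=C\[Si](C)(C)C)cc1 | intermediate
17 | phosphonium enolate: PMe3 on C13 of the acrylate of 16, enolate on C11/C12 | C[P+](C)(C)CC=C([O-])O[C@H](/C=C(/COCc1ccc(OC)cc1)CC1OCCO1)[C@H]1O[C@@H]1C/C(CO[Si](C)(C)C(C)(C)C)=C\[Si](C)(C)C | intermediate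
18 | trans-lactone with C11–CH2PMe3+ (C11 epimers) and C8 alkoxide | C[P+](C)(C)CC1C(=O)O[C@H](/C=C(/COCc2ccc(OC)cc2)CC2OCCO2)[C@H]1[C@H]([O-])C/C(CO[Si](C)(C)C(C)(C)C)=C\[Si](C)(C)C | intermediate
19 | (6R,7R,8R)-α-methylene lactone with free C8 hydroxyl | C=C1C(=O)O[C@H](/C=C(/COCc2ccc(OC)cc2)CC2OCCO2)[C@H]1[C@H](O)C/C(CO[Si](C)(C)C(C)(C)C)=C\[Si](C)(C)C | intermediate
20 | 3-methylbutanoyl chloride | CC(C)CC(=O)Cl | starting material
21 | 8-O-(3-methylbutanoate) of 19 | C=C1C(=O)O[C@H](/C=C(/COCc2ccc(OC)cc2)CC2OCCO2)[C@H]1[C@H](OC(=O)CC(C)C)C/C(CO[Si](C)(C)C(C)(C)C)=C\[Si](C)(C)C | intermediate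
22 | C15 alcohol (PMB removed from 21) | C=C1C(=O)O[C@H](/C=C(/CO)CC2OCCO2)[C@H]1[C@H](OC(=O)CC(C)C)C/C(CO[Si](C)(C)C(C)(C)C)=C\[Si](C)(C)C | intermediate
23 | acetic anhydride | CC(=O)OC(C)=O | starting material
24 | C15 acetate | C=C1C(=O)O[C@H](/C=C(/COC(C)=O)CC2OCCO2)[C@H]1[C@H](OC(=O)CC(C)C)C/C(CO[Si](C)(C)C(C)(C)C)=C\[Si](C)(C)C | intermediate
25 | C1 alkenyl iodide (iodine cis to C9) | C=C1C(=O)O[C@H](/C=C(/COC(C)=O)CC2OCCO2)[C@H]1[C@H](OC(=O)CC(C)C)C/C(CO[Si](C)(C)C(C)(C)C)=C\I | intermediate
26 | N-[1-(2-triethylsilyloxyethoxy)alkyl]-2,4,6-trimethylpyridinium triflate at C2 (C2 epimers) | C=C1C(=O)O[C@H](/C=C(/COC(C)=O)CC(OCCO[Si](CC)(CC)CC)[n+]2c(C)cc(C)cc2C)[C@H]1[C@H](OC(=O)CC(C)C)C/C(CO[Si](C)(C)C(C)(C)C)=C\I.[O-]S(=O)(=O)C(F)(F)F | intermediate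
27 | C2 aldehyde (β,γ-unsaturated) with C1 iodide | C=C1C(=O)O[C@H](/C=C(/COC(C)=O)CC=O)[C@H]1[C@H](OC(=O)CC(C)C)C/C(CO[Si](C)(C)C(C)(C)C)=C\I | intermediate
28 | ten-membered carbinol, C14–OTBS, mixture of C2 epimers | C=C1C(=O)O[C@@H]2/C=C(/COC(C)=O)CC(O)/C=C(/CO[Si](C)(C)C(C)(C)C)C[C@@H](OC(=O)CC(C)C)[C@@H]12 | intermediate
29 | ten-membered C2 ketone | C=C1C(=O)O[C@@H]2/C=C(/COC(C)=O)CC(=O)/C=C(/CO[Si](C)(C)C(C)(C)C)C[C@@H](OC(=O)CC(C)C)[C@@H]12 | intermediate
30 | (2S,6R,7R,8R)-alcohol with C14–OTBS | C=C1C(=O)O[C@@H]2/C=C(/COC(C)=O)C[C@H](O)/C=C(/CO[Si](C)(C)C(C)(C)C)C[C@@H](OC(=O)CC(C)C)[C@@H]12 | intermediate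
31 | (2S,6R,7R,8R)-2,14-diol | C=C1C(=O)O[C@@H]2/C=C(/COC(C)=O)C[C@H](O)/C=C(/CO)C[C@@H](OC(=O)CC(C)C)[C@@H]12 | intermediate
32 | CNP0524123.1 | C=C1C(=O)O[C@@H]2/C=C(/COC(C)=O)C[C@H](O)/C=C(/C=O)C[C@@H](OC(=O)CC(C)C)[C@@H]12 | target

**Totals and risks**

Total step count: 19. Longest linear sequence: 19 steps (1 to 32).

Step 9, the proposed new method, is the least secure. The acrylate-derived phosphonium enolate may be too weak a nucleophile for SN2 attack at the internal, inductively deactivated epoxide carbon. Intermolecular Rauhut–Currier oligomerisation, or alkoxide-driven migration of the lactone acyl group from O6 to O8, could then become the main process. The fallback uses known reaction types and replaces steps 8 and 9. It sets out from epoxy alcohol 14. Steglich esterification with diethylphosphonoacetic acid (DCC, DMAP cat., CH2Cl2) should give the phosphonoacetate ester F1. Deprotonation (NaH, THF, LiClO4 as epoxide activator, 0 → 40 °C) should bring about the same 5-exo-tet opening at C7, with inversion, by the phosphonate-stabilised carbanion, giving the α-(diethoxyphosphoryl) lactone alcohol F2. Horner–Wadsworth–Emmons methylenation with aqueous formaldehyde and K2CO3 (THF, 23 °C) then installs C13, and the route is rejoined at 19.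

Step 15 is the second risk. Closure of the strained ten-membered ring is slow, so intermolecular coupling, simple reduction of the carbon–iodine bond and migration of the β,γ-double bond of the aldehyde into conjugation can outrun it. The fallback sets out from aldehyde 27. Pinnick oxidation (NaClO2, NaH2PO4, 2-methylbut-2-ene, tBuOH/H2O) should give the carboxylic acid F3, which is converted into the S-(pyridin-2-yl) thioester F4 (2,2'-dipyridyl disulfide, PPh3, CH2Cl2). A nickel-catalysed reductive acylation of the alkenyl iodide by the thioester (NiBr2(MeOCH2CH2OMe), 4,4'-di-tert-butyl-2,2'-bipyridine, zinc dust, DMA, high dilution) would close the ring at the ketone oxidation level. The route is thus rejoined at enone 29 and step 16 falls away. The ring closure then no longer passes through the aldehyde and creates no stereocentre.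

Step 17 is the third risk. Facial selectivity may be poor if the conformational preference of the ten-membered enone opposes the catalyst, and conjugate reduction may compete. The fallback sets out from carbinol 28, and steps 16 and 17 fall away. The C2 epimers are separated by chromatography; the 2S epimer is 30 itself. The 2R epimer F5 is inverted by a Mitsunobu reaction with formic acid (PPh3, diisopropyl azodicarboxylate, THF, 0 °C) to the 2S formate F6. The formate is cleaved beside the acetate and the isovalerate with KHCO3 in aqueous methanol at 0 °C, which rejoins the route at 30.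

**Further compounds**

F1 | step 9 | 6-O-(diethylphosphonoacetate) of epoxy alcohol 14 | COc1ccc(COC/C(CC2OCCO2)=C/[C@@H](OC(=O)CP(=O)(OCC)OCC)[C@H]2O[C@@H]2C/C(CO[Si](C)(C)C(C)(C)C)=C\[Si](C)(C)C)cc1
F2 | step 9 | α-(diethoxyphosphoryl) lactone alcohol (C11 epimers; 6R,7R,8R) | CCOP(=O)(OCC)C1C(=O)O[C@H](/C=C(/COCc2ccc(OC)cc2)CC2OCCO2)[C@H]1[C@H](O)C/C(CO[Si](C)(C)C(C)(C)C)=C\[Si](C)(C)C
F3 | step 15 | C2 carboxylic acid corresponding to aldehyde 27 | C=C1C(=O)O[C@H](/C=C(/COC(C)=O)CC(=O)O)[C@H]1[C@H](OC(=O)CC(C)C)C/C(CO[Si](C)(C)C(C)(C)C)=C\I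
F4 | step 15 | S-(pyridin-2-yl) thioester of F3 | C=C1C(=O)O[C@H](/C=C(/COC(C)=O)CC(=O)Sc2ccccn2)[C@H]1[C@H](OC(=O)CC(C)C)C/C(CO[Si](C)(C)C(C)(C)C)=C\I
F5 | step 17 | (2R,6R,7R,8R)-epimer of 30 | C=C1C(=O)O[C@@H]2/C=C(/COC(C)=O)C[C@@H](O)/C=C(/CO[Si](C)(C)C(C)(C)C)C[C@@H](OC(=O)CC(C)C)[C@@H]12
F6 | step 17 | (2S)-2-O-formate of 30 | C=C1C(=O)O[C@@H]2/C=C(/COC(C)=O)C[C@H](OC=O)/C=C(/CO[Si](C)(C)C(C)(C)C)C[C@@H](OC(=O)CC(C)C)[C@@H]12
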